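The route rests on closing the cyclohexane ring (C5–C10, elemane numbering) last, at C5–C6, by an intramolecular carbonyl-ene reaction. It exploits the isopulegol-like motif of the target: the C6 oxygen on the six-membered ring, trans to the C5 substituent that carries the C4=C3 methylidene. In one operation the step forms C5–C6, sets C5 and C6, creates the exocyclic alkene and, through the C6 alkoxide, closes the C6–O–C12 lactone ring. Its precursor is an open-chain C6 aldehyde with a Z-trisubstituted C4=C5 alkene; C10 comes from a copper-catalysed allylic substitution and C7/C8 from an auxiliary-controlled syn aldol of an itaconate unit.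

Key step: step 13

Remark: elemane numbering is used throughout. C10 is the quaternary ring carbon (C14 methyl, C1=C2 vinyl), C5 carries C4(=C3H2)–C15H2O, C6 carries the lactone oxygen, C7 carries C11(=C13H2)–C12(=O), C8 carries the ester oxygen and C9 is the ring CH2; α is the face opposite to the C14 methyl group (5α-H, 6β-H, 7α-H, 8β-H).
Remark: compounds 1, 6, 15, 17 and 25 are taken as purchased; the facial sense of the ligand in step 5 is assumed to be selectable by choice of its enantiomer.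

Step 1
Reactants: 1 tert-butyl(but-3-yn-1-yloxy)dimethylsilane
Product: 4 (2E)-5-(tert-butyldimethylsilyloxy)-3-methylpent-2-en-1-ol, via alkenyldimethylalane 2 (not isolated), via lithium alkenylalanate 3 (not isolated)
Conditions: Me3Al, Cp2ZrCl2 (cat.), CH2Cl2, 0 °C → rt; then n-BuLi, THF, −78 °C; (CH2O)n, → rt
Reagents that add atoms: trimethylaluminium C[Al](C)C; formaldehyde (as paraformaldehyde) C=O
Why: Zirconium-catalysed Negishi carboalumination adds CH3–Al syn across the terminal alkyne with the methyl on the internal carbon, and the alanate adds to formaldehyde with retention, which fixes the E geometry.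

Step 2
Reactants: 4 (2E)-5-(tert-butyldimethylsilyloxy)-3-methylpent-2-en-1-ol
Product: 5 (2E)-5-(tert-butyldimethylsilyloxy)-3-methylpent-2-en-1-yl diethyl phosphate
Conditions: ClP(O)(OEt)2, Et3N, DMAP (cat.), CH2Cl2, 0 °C
Reagents that add atoms: diethyl chlorophosphate CCOP(=O)(Cl)OCC
Why: Routine phosphorylation of a primary allylic alcohol gives the leaving group needed for copper-catalysed SN2′ substitution.

Step 3
Reactants: 6 prop-2-yn-1-ol
Product: 8 (2Z)-3-iodo-2-methylprop-2-en-1-ol, via alkenylmagnesium alkoxide 7 (not isolated)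
Conditions: MeMgBr, CuI (10 mol %), THF, −10 °C → rt; then I2, −78 → 0 °C
Reagents that add atoms: methylmagnesium bromide C[Mg]Br; iodine II
Why: Alkoxide-directed, copper-catalysed anti-carbomagnesiation places methyl on C2 and magnesium cis to the CH2O group, and iodinolysis with retention gives the Z vinyl iodide.

Step 4
Reactants: 8 (2Z)-3-iodo-2-methylprop-2-en-1-ol
Product: 9 tert-butyl{[(2Z)-3-iodo-2-methylprop-2-en-1-yl]oxy}diphenylsilane
Conditions: TBDPSCl, imidazole, CH2Cl2, rt
Reagents that add atoms: tert-butyl(chloro)diphenylsilane CC(C)(C)[Si](Cl)(c1ccccc1)c1ccccc1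
Why: Routine silylation; the bulky TBDPS group survives the later acid steps and resists O-to-C silyl migration in the derived alkenyllithium.

Step 5
Reactants: 5 (2E)-5-(tert-butyldimethylsilyloxy)-3-methylpent-2-en-1-yl diethyl phosphate; 9 tert-butyl{[(2Z)-3-iodo-2-methylprop-2-en-1-yl]oxy}diphenylsilane
Product: 12 (3S,4Z)-1-(tert-butyldimethylsilyloxy)-6-(tert-butyldiphenylsilyloxy)-3-ethenyl-3,5-dimethylhex-4-ene, via alkenyllithium 10 (not isolated), via alkenyldiethylalane 11 (not isolated)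
Conditions: 9, t-BuLi, Et2O, −78 °C; Et2AlCl, −78 → 0 °C; then 5, CuCl2·2H2O (2 mol %), chiral sulfonate-bearing imidazolinium salt (NHC precursor, 2 mol %), THF, −15 °C
Reagents that add atoms: none
Why: Iodine–lithium exchange and transmetalation give a configurationally stable Z-alkenylalane, and NHC–copper-catalysed enantioselective allylic substitution (SN2′) on the γ,γ-disubstituted phosphate should create the C10 quaternary centre together with its vinyl group, the ligand enantiomer being chosen for the S configuration.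

Step 6
Reactants: 12 (3S,4Z)-1-(tert-butyldimethylsilyloxy)-6-(tert-butyldiphenylsilyloxy)-3-ethenyl-3,5-dimethylhex-4-ene
Product: 13 (3S,4Z)-6-(tert-butyldiphenylsilyloxy)-3-ethenyl-3,5-dimethylhex-4-en-1-ol
Conditions: CSA (10 mol %), MeOH/CH2Cl2, 0 °C
Reagents that add atoms: none
Why: Acid-catalysed methanolysis should cleave the primary TBS ether much faster than the primary TBDPS ether.

Step 7
Reactants: 13 (3S,4Z)-6-(tert-butyldiphenylsilyloxy)-3-ethenyl-3,5-dimethylhex-4-en-1-ol
Product: 14 (3S,4Z)-6-(tert-butyldiphenylsilyloxy)-3-ethenyl-3,5-dimethylhex-4-enal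
Conditions: Dess–Martin periodinane, NaHCO3, CH2Cl2, 0 °C → rt
Reagents that add atoms: none
Why: Dess–Martin oxidation of a primary alcohol; the aldehyde has no α-stereocentre and cannot move into conjugation past the quaternary carbon.

Step 8
Reactants: 15 dimethyl itaconate
Product: 16 3-(methoxycarbonyl)but-3-enoic acid
Conditions: LiOH·H2O (1.0 equiv), THF/H2O, 0 °C; aq. HCl
Reagents that add atoms: lithium hydroxide [Li+].[OH-]
Why: One equivalent of hydroxide should saponify the unconjugated, less hindered ester in preference to the α-substituted acrylate ester.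

Step 9
Reactants: 16 3-(methoxycarbonyl)but-3-enoic acid; 17 (4R)-4-benzyl-1,3-thiazolidine-2-thione
Product: 18 methyl 4-[(4R)-4-benzyl-2-sulfanylidene-1,3-thiazolidin-3-yl]-2-methylidene-4-oxobutanoate
Conditions: EDC·HCl, DMAP (cat.), CH2Cl2, 0 °C → rt
Reagents that add atoms: none
Why: Carbodiimide coupling N-acylates the thiazolidinethione under conditions mild enough to leave the 1,1-disubstituted alkene out of conjugation.

Step 10
Reactants: 14 (3S,4Z)-6-(tert-butyldiphenylsilyloxy)-3-ethenyl-3,5-dimethylhex-4-enal; 18 methyl 4-[(4R)-4-benzyl-2-sulfanylidene-1,3-thiazolidin-3-yl]-2-methylidene-4-oxobutanoate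
Product: 19 methyl 2-[(2R,3S,5S,6Z)-1-[(4R)-4-benzyl-2-sulfanylidene-1,3-thiazolidin-3-yl]-8-(tert-butyldiphenylsilyloxy)-5-ethenyl-3-hydroxy-5,7-dimethyl-1-oxooct-6-en-2-yl]prop-2-enoate
Conditions: 18, TiCl4, i-Pr2NEt, NMP, CH2Cl2, 0 °C; then 14, −78 → −40 °C
Reagents that add atoms: none
Why: The titanium Z-enolate of the N-acylthiazolidinethione should react at its α-carbon through a Zimmerman–Traxler chair in the Evans-syn mode, so that the R-auxiliary sets C7 (R) and C8 (S) as the syn pair irrespective of the remote C10 centre.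

Step 11
Reactants: 19 methyl 2-[(2R,3S,5S,6Z)-1-[(4R)-4-benzyl-2-sulfanylidene-1,3-thiazolidin-3-yl]-8-(tert-butyldiphenylsilyloxy)-5-ethenyl-3-hydroxy-5,7-dimethyl-1-oxooct-6-en-2-yl]prop-2-enoate
Product: 20 methyl 2-[(2R,3S,5S,6Z)-1-[(4R)-4-benzyl-2-sulfanylidene-1,3-thiazolidin-3-yl]-8-(tert-butyldiphenylsilyloxy)-5-ethenyl-5,7-dimethyl-1-oxo-3-(triethylsilyloxy)oct-6-en-2-yl]prop-2-enoate
Conditions: TESOTf, 2,6-lutidine, CH2Cl2, −78 °C
Reagents that add atoms: triethylsilyl trifluoromethanesulfonate CC[Si](CC)(CC)OS(=O)(=O)C(F)(F)F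
Why: Low-temperature silylation caps the C8 hydroxyl before it can lactonise onto the C12 ester or be eliminated.

Step 12
Reactants: 20 methyl 2-[(2R,3S,5S,6Z)-1-[(4R)-4-benzyl-2-sulfanylidene-1,3-thiazolidin-3-yl]-8-(tert-butyldiphenylsilyloxy)-5-ethenyl-5,7-dimethyl-1-oxo-3-(triethylsilyloxy)oct-6-en-2-yl]prop-2-enoate
Product: 21 methyl 2-[(2R,3S,5S,6Z)-8-(tert-butyldiphenylsilyloxy)-5-ethenyl-5,7-dimethyl-1-oxo-3-(triethylsilyloxy)oct-6-en-2-yl]prop-2-enoate
Conditions: i-Bu2AlH (1.5 equiv), CH2Cl2, −78 °C; aq. potassium sodium tartrate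
Reagents that add atoms: none
Why: The activated N-acylthiazolidinethione should be reduced at −78 °C to a stable tetrahedral aluminium adduct that gives the aldehyde on work-up, faster than the methyl ester reacts; the crude aldehyde is used at once.

Step 13
Reactants: 21 methyl 2-[(2R,3S,5S,6Z)-8-(tert-butyldiphenylsilyloxy)-5-ethenyl-5,7-dimethyl-1-oxo-3-(triethylsilyloxy)oct-6-en-2-yl]prop-2-enoate
Product: 23 15-(tert-butyldiphenylsilyloxy)-8α-(triethylsilyloxy)elema-1,3,11(13)-trien-12,6α-olide, via hydroxy ester 22 (not isolated)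
Conditions: Me2AlCl (2 equiv), CH2Cl2, −78 → 0 °C, then rt
Reagents that add atoms: none
Why: Me2AlCl activates the C6 aldehyde, C5 of the C4=C5 alkene attacks C6 while a hydrogen of the C3 methyl group passes to the carbonyl oxygen through a six-membered ene transition state, and the aluminium alkoxide formed at C6 then displaces methoxide from the C12 ester. The closest known reaction is the Lewis acid-promoted intramolecular carbonyl-ene cyclisation of citronellal to isopulegol. The carbocycle closes in a 6-exo-trig sense (carbonyl oxygen and the new C4=C3 double bond both end outside the ring), and the lactone closes by 5-exo-trig acyl substitution. C6 is controlled by the chair transition state in which the C7 and C8 substituents are equatorial and the C10 methyl is axial, so that the complexed oxygen must be equatorial (an axial oxygen would be 1,3-diaxial to that methyl); C5 is controlled by allylic 1,3-strain, because only attack on the alkene face that makes C4 equatorial keeps the Z-CH2OSi group away from C9. The step needs chemoselectivity for the trisubstituted alkene over the vinyl and acrylate groups (it is the only electron-rich alkene with an allylic hydrogen in reach), regioselectivity of hydrogen transfer (secured by the Z geometry, which puts the C3 methyl and not the C15 methylene next to the carbonyl oxygen) and retention of C7 (secured by the low temperature and the non-basic, proton-scavenging Lewis acid).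

Step 14
Reactants: 23 15-(tert-butyldiphenylsilyloxy)-8α-(triethylsilyloxy)elema-1,3,11(13)-trien-12,6α-olide
Product: 24 15-(tert-butyldiphenylsilyloxy)-8α-hydroxyelema-1,3,11(13)-trien-12,6α-olide
Conditions: PPTS, MeOH, rt
Reagents that add atoms: none
Why: Mild acid methanolysis should remove the secondary TES ether and leave the TBDPS ether and the lactone intact.

Step 15
Reactants: 25 (2E)-but-2-enal
Product: 27 (2Z)-2-bromobut-2-enal, via dibromide 26 (not isolated)
Conditions: Br2, CH2Cl2, 0 °C; then Et3N, 0 °C → rt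
Reagents that add atoms: bromine BrBr
Why: Bromine adds across the enal double bond and triethylamine removes the acidic α-hydrogen with loss of the β-bromide, giving the more stable Z α-bromoenal (bromine cis to methyl).

Step 16
Reactants: 27 (2Z)-2-bromobut-2-enal
Product: 28 (2Z)-2-bromobut-2-en-1-ol
Conditions: NaBH4, CeCl3·7H2O, MeOH, 0 °C
Reagents that add atoms: none
Why: Luche 1,2-reduction of the enal leaves the vinyl bromide and its geometry untouched.

Step 17
Reactants: 28 (2Z)-2-bromobut-2-en-1-ol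
Product: 29 {[(2Z)-2-bromobut-2-en-1-yl]oxy}(tert-butyl)dimethylsilane
Conditions: TBSCl, imidazole, CH2Cl2, rt
Reagents that add atoms: tert-butyl(chloro)dimethylsilane CC(C)(C)[Si](C)(C)Cl
Why: Routine silylation of a primary allylic alcohol.

Step 18
Reactants: 29 {[(2Z)-2-bromobut-2-en-1-yl]oxy}(tert-butyl)dimethylsilane
Product: 31 (2Z)-2-[(tert-butyldimethylsilyloxy)methyl]but-2-enoic acid, via vinyllithium 30 (not isolated)
Conditions: t-BuLi (2.1 equiv), Et2O, −78 °C; CO2; aq. HCl to pH 3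
Reagents that add atoms: carbon dioxide O=C=O
Why: Bromine–lithium exchange and carboxylation at −78 °C both proceed with retention at the alkene, so the carboxyl group ends up cis to the methyl group (Z acid).

Step 19
Reactants: 24 15-(tert-butyldiphenylsilyloxy)-8α-hydroxyelema-1,3,11(13)-trien-12,6α-olide; 31 (2Z)-2-[(tert-butyldimethylsilyloxy)methyl]but-2-enoic acid
Product: 33 15-(tert-butyldiphenylsilyloxy)-8α-{(2Z)-2-[(tert-butyldimethylsilyloxy)methyl]but-2-enoyloxy}elema-1,3,11(13)-trien-12,6α-olide, via mixed anhydride 32 (not isolated)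
Conditions: 31, 2,4,6-trichlorobenzoyl chloride, Et3N, toluene, rt; then 24, DMAP, toluene, rt
Reagents that add atoms: none
Why: Yamaguchi esterification through the mixed anhydride should acylate the equatorial C8 hydroxyl with retention at C8, a short reaction time at room temperature limiting Z-to-E isomerisation of the acyl group.

Step 20
Reactants: 33 15-(tert-butyldiphenylsilyloxy)-8α-{(2Z)-2-[(tert-butyldimethylsilyloxy)methyl]but-2-enoyloxy}elema-1,3,11(13)-trien-12,6α-olide
Product: 34 15-hydroxy-8α-[(2Z)-2-(hydroxymethyl)but-2-enoyloxy]elema-1,3,11(13)-trien-12,6α-olide (CNP0111202.1)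
Conditions: HF·pyridine, pyridine, THF, 0 °C → rt
Reagents that add atoms: none
Why: Buffered fluoride should cleave both primary silyl ethers without touching the α-methylene lactone or the unsaturated ester.

Compound list
1 | tert-butyl(but-3-yn-1-yloxy)dimethylsilane | C#CCCO[Si](C)(C)C(C)(C)C | starting material
2 | [(1E)-4-(tert-butyldimethylsilyloxy)-2-methylbut-1-en-1-yl]dimethylalane | C[Al](C)/C=C(\C)CCO[Si](C)(C)C(C)(C)C | intermediate
3 | lithium butyl[(1E)-4-(tert-butyldimethylsilyloxy)-2-methylbut-1-en-1-yl]dimethylalanate | [Li+].CCCC[Al-](C)(C)/C=C(\C)CCO[Si](C)(C)C(C)(C)C | intermediate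
4 | (2E)-5-(tert-butyldimethylsilyloxy)-3-methylpent-2-en-1-ol | OC/C=C(\C)CCO[Si](C)(C)C(C)(C)C | intermediate
5 | (2E)-5-(tert-butyldimethylsilyloxy)-3-methylpent-2-en-1-yl diethyl phosphate | CCOP(=O)(OCC)OC/C=C(\C)CCO[Si](C)(C)C(C)(C)C | intermediate
6 | prop-2-yn-1-ol | C#CCO | starting material
7 | bromomagnesium (2Z)-3-(bromomagnesio)-2-methylprop-2-en-1-olate | Br[Mg]/C=C(/C)CO[Mg]Br | intermediate
8 | (2Z)-3-iodo-2-methylprop-2-en-1-ol | I/C=C(/C)CO | intermediate
9 | tert-butyl{[(2Z)-3-iodo-2-methylprop-2-en-1-yl]oxy}diphenylsilane | I/C=C(/C)CO[Si](c1ccccc1)(c1ccccc1)C(C)(C)C | intermediate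
10 | [(1Z)-3-(tert-butyldiphenylsilyloxy)-2-methylprop-1-en-1-yl]lithium | [Li]/C=C(/C)CO[Si](c1ccccc1)(c1ccccc1)C(C)(C)C | intermediate
11 | [(1Z)-3-(tert-butyldiphenylsilyloxy)-2-methylprop-1-en-1-yl]diethylalane | CC[Al](CC)/C=C(/C)CO[Si](c1ccccc1)(c1ccccc1)C(C)(C)C | intermediate
12 | (3S,4Z)-1-(tert-butyldimethylsilyloxy)-6-(tert-butyldiphenylsilyloxy)-3-ethenyl-3,5-dimethylhex-4-ene | C=C[C@](C)(CCO[Si](C)(C)C(C)(C)C)/C=C(/C)CO[Si](c1ccccc1)(c1ccccc1)C(C)(C)C | intermediate
13 | (3S,4Z)-6-(tert-butyldiphenylsilyloxy)-3-ethenyl-3,5-dimethylhex-4-en-1-ol | C=C[C@](C)(CCO)/C=C(/C)CO[Si](c1ccccc1)(c1ccccc1)C(C)(C)C | intermediate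
14 | (3S,4Z)-6-(tert-butyldiphenylsilyloxy)-3-ethenyl-3,5-dimethylhex-4-enal | C=C[C@](C)(CC=O)/C=C(/C)CO[Si](c1ccccc1)(c1ccccc1)C(C)(C)C | intermediate
15 | dimethyl itaconate (dimethyl 2-methylidenebutanedioate) | COC(=O)CC(=C)C(=O)OC | starting material
16 | 3-(methoxycarbonyl)but-3-enoic acid | OC(=O)CC(=C)C(=O)OC | intermediate
17 | (4R)-4-benzyl-1,3-thiazolidine-2-thione | S=C1N[C@H](Cc2ccccc2)CS1 | starting material
18 | methyl 4-[(4R)-4-benzyl-2-sulfanylidene-1,3-thiazolidin-3-yl]-2-methylidene-4-oxobutanoate | COC(=O)C(=C)CC(=O)N1C(=S)SC[C@H]1Cc1ccccc1 | intermediate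
19 | methyl 2-[(2R,3S,5S,6Z)-1-[(4R)-4-benzyl-2-sulfanylidene-1,3-thiazolidin-3-yl]-8-(tert-butyldiphenylsilyloxy)-5-ethenyl-3-hydroxy-5,7-dimethyl-1-oxooct-6-en-2-yl]prop-2-enoate | C=C[C@](C)(C[C@H](O)[C@@H](C(=C)C(=O)OC)C(=O)N1C(=S)SC[C@H]1Cc1ccccc1)/C=C(/C)CO[Si](c1ccccc1)(c1ccccc1)C(C)(C)C | intermediate
20 | methyl 2-[(2R,3S,5S,6Z)-1-[(4R)-4-benzyl-2-sulfanylidene-1,3-thiazolidin-3-yl]-8-(tert-butyldiphenylsilyloxy)-5-ethenyl-5,7-dimethyl-1-oxo-3-(triethylsilyloxy)oct-6-en-2-yl]prop-2-enoate | C=C[C@](C)(C[C@H](O[Si](CC)(CC)CC)[C@@H](C(=C)C(=O)OC)C(=O)N1C(=S)SC[C@H]1Cc1ccccc1)/C=C(/C)CO[Si](c1ccccc1)(c1ccccc1)C(C)(C)C | intermediate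
21 | methyl 2-[(2R,3S,5S,6Z)-8-(tert-butyldiphenylsilyloxy)-5-ethenyl-5,7-dimethyl-1-oxo-3-(triethylsilyloxy)oct-6-en-2-yl]prop-2-enoate | C=C[C@](C)(C[C@H](O[Si](CC)(CC)CC)[C@@H](C(=C)C(=O)OC)C=O)/C=C(/C)CO[Si](c1ccccc1)(c1ccccc1)C(C)(C)C | intermediate
22 | methyl 15-(tert-butyldiphenylsilyloxy)-6α-hydroxy-8α-(triethylsilyloxy)elema-1,3,11(13)-trien-12-oate | C=C[C@]1(C)C[C@H](O[Si](CC)(CC)CC)[C@@H](C(=C)C(=O)OC)[C@H](O)[C@H]1C(=C)CO[Si](c1ccccc1)(c1ccccc1)C(C)(C)C | intermediate
23 | 15-(tert-butyldiphenylsilyloxy)-8α-(triethylsilyloxy)elema-1,3,11(13)-trien-12,6α-olide | C=C[C@]1(C)C[C@H](O[Si](CC)(CC)CC)[C@H]2C(=C)C(=O)O[C@@H]2[C@H]1C(=C)CO[Si](c1ccccc1)(c1ccccc1)C(C)(C)C | intermediate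
24 | 15-(tert-butyldiphenylsilyloxy)-8α-hydroxyelema-1,3,11(13)-trien-12,6α-olide | C=C[C@]1(C)C[C@H](O)[C@H]2C(=C)C(=O)O[C@@H]2[C@H]1C(=C)CO[Si](c1ccccc1)(c1ccccc1)C(C)(C)C | intermediate
25 | (2E)-but-2-enal | C/C=C/C=O | starting material
26 | 2,3-dibromobutanal | CC(Br)C(Br)C=O | intermediate
27 | (2Z)-2-bromobut-2-enal | C/C=C(\Br)C=O | intermediate
28 | (2Z)-2-bromobut-2-en-1-ol | C/C=C(\Br)CO | intermediate
29 | {[(2Z)-2-bromobut-2-en-1-yl]oxy}(tert-butyl)dimethylsilane | C/C=C(\Br)CO[Si](C)(C)C(C)(C)C | intermediate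
30 | [(2E)-1-(tert-butyldimethylsilyloxy)but-2-en-2-yl]lithium (lithium in place of bromine, geometry retained) | C/C=C(\[Li])CO[Si](C)(C)C(C)(C)C | intermediate
31 | (2Z)-2-[(tert-butyldimethylsilyloxy)methyl]but-2-enoic acid | C/C=C(\C(=O)O)CO[Si](C)(C)C(C)(C)C | intermediate
32 | (2Z)-2-[(tert-butyldimethylsilyloxy)methyl]but-2-enoic 2,4,6-trichlorobenzoic anhydride | C/C=C(\C(=O)OC(=O)c1c(Cl)cc(Cl)cc1Cl)CO[Si](C)(C)C(C)(C)C | intermediate
33 | 15-(tert-butyldiphenylsilyloxy)-8α-{(2Z)-2-[(tert-butyldimethylsilyloxy)methyl]but-2-enoyloxy}elema-1,3,11(13)-trien-12,6α-olide | C=C[C@]1(C)C[C@H](OC(=O)/C(=C\C)CO[Si](C)(C)C(C)(C)C)[C@H]2C(=C)C(=O)O[C@@H]2[C@H]1C(=C)CO[Si](c1ccccc1)(c1ccccc1)C(C)(C)C | intermediate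
34 | 15-hydroxy-8α-[(2Z)-2-(hydroxymethyl)but-2-enoyloxy]elema-1,3,11(13)-trien-12,6α-olide; (3aR,4S,6S,7R,7aR)-6-ethenyl-7-(3-hydroxyprop-1-en-2-yl)-6-methyl-3-methylidene-2-oxooctahydro-1-benzofuran-4-yl (2Z)-2-(hydroxymethyl)but-2-enoate | C=C[C@]1(C)C[C@H](OC(=O)/C(=C\C)CO)[C@H]2C(=C)C(=O)O[C@@H]2[C@H]1C(=C)CO | target

Total step count: 20. Longest linear sequence: 12 steps (1, 2, 5, 6, 7, 10, 11, 12, 13, 14, 19, 20).

Steps most likely to fail

Step 13. The doubly activated C7–H of aldehyde 21 may be lost before the ring closes, by epimerisation or by migration of the C11=C13 double bond into conjugation with the aldehyde. The fallback sets out from aldehyde 14 and leaves the methylidene group out until the lactone is in place. Thiazolidinethione 17 is acylated with methyl 4-chloro-4-oxobutanoate (Et3N, CH2Cl2) to methyl 4-[(4R)-4-benzyl-2-sulfanylidene-1,3-thiazolidin-3-yl]-4-oxobutanoate F1. The titanium aldol of step 10 with 14 should then give the 13-nor analogue of 19 F2, silylation the 13-nor analogue of 20 F3, and i-Bu2AlH the 13-nor analogue of 21 F4, whose C7–H is only α to the aldehyde. Me2AlCl closes the ring by the same carbonyl-ene reaction through the 13-nor analogue of 22 F5 to 15-(tert-butyldiphenylsilyloxy)-8α-(triethylsilyloxy)-13-norelema-1,3-dien-12,6α-olide F6. α-Methylenation of the lactone (LDA, THF, −78 °C, then Eschenmoser's salt) gives the 11-[(dimethylamino)methyl] derivative of F6 F7, and MeI followed by NaHCO3 brings the route back to 23.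

Step 5. The hindered β,β-disubstituted alkenylalane may couple slowly, leak into the linear SN2 product, or give poor enantioselectivity at C10. The fallback sets out from iodide 9 and builds C10 by a Claisen rearrangement without absolute control. Stannylcupration of but-2-yn-1-ol gives (2E)-3-(tributylstannyl)but-2-en-1-ol F8, and Stille coupling with 9 (Pd(PPh3)4, CuI, DMF) gives (2E,4Z)-6-(tert-butyldiphenylsilyloxy)-3,5-dimethylhexa-2,4-dien-1-ol F9. Vinyl ether exchange (ethyl vinyl ether, Hg(OAc)2) gives tert-butyl{[(2Z,4E)-6-(ethenyloxy)-2,4-dimethylhexa-2,4-dien-1-yl]oxy}diphenylsilane F10, and heating in toluene gives racemic (4Z)-6-(tert-butyldiphenylsilyloxy)-3-ethenyl-3,5-dimethylhex-4-enal F11. The auxiliary-controlled aldol of step 10 then gives 19 together with the C10 epimer of 19 F12; the two diastereomers are separated by chromatography and the route is rejoined at 19.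

Step 19. The activated Z acid may isomerise to the E acyl group through reversible conjugate addition of DMAP, or acylation of the hindered C8 hydroxyl may be so slow that the lactone migrates to O8. The fallback sets out from alcohol 24 and vinyl bromide 29 and builds the ester carbonyl instead of activating an acid: palladium-catalysed alkoxycarbonylation (Pd(OAc)2, Xantphos, CO at 1 atm, Et3N, toluene, 70 °C) should give 33 directly, the alkene geometry being held by the vinyl–palladium bond. It makes no new compound and returns to the route at 33.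

Further compounds
F1 | step 13 | methyl 4-[(4R)-4-benzyl-2-sulfanylidene-1,3-thiazolidin-3-yl]-4-oxobutanoate | COC(=O)CCC(=O)N1C(=S)SC[C@H]1Cc1ccccc1
F2 | step 13 | 13-nor analogue of 19 (CH2 in place of C(=CH2) at C11) | C=C[C@](C)(C[C@H](O)[C@@H](CC(=O)OC)C(=O)N1C(=S)SC[C@H]1Cc1ccccc1)/C=C(/C)CO[Si](c1ccccc1)(c1ccccc1)C(C)(C)C
F3 | step 13 | 13-nor analogue of 20 | C=C[C@](C)(C[C@H](O[Si](CC)(CC)CC)[C@@H](CC(=O)OC)C(=O)N1C(=S)SC[C@H]1Cc1ccccc1)/C=C(/C)CO[Si](c1ccccc1)(c1ccccc1)C(C)(C)C
F4 | step 13 | 13-nor analogue of 21 | C=C[C@](C)(C[C@H](O[Si](CC)(CC)CC)[C@@H](CC(=O)OC)C=O)/C=C(/C)CO[Si](c1ccccc1)(c1ccccc1)C(C)(C)C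
F5 | step 13 | 13-nor analogue of 22 | C=C[C@]1(C)C[C@H](O[Si](CC)(CC)CC)[C@@H](CC(=O)OC)[C@H](O)[C@H]1C(=C)CO[Si](c1ccccc1)(c1ccccc1)C(C)(C)C
F6 | step 13 | 15-(tert-butyldiphenylsilyloxy)-8α-(triethylsilyloxy)-13-norelema-1,3-dien-12,6α-olide | C=C[C@]1(C)C[C@H](O[Si](CC)(CC)CC)[C@H]2CC(=O)O[C@@H]2[C@H]1C(=C)CO[Si](c1ccccc1)(c1ccccc1)C(C)(C)C
F7 | step 13 | 11-[(dimethylamino)methyl] derivative of F6 (C11 epimers) | C=C[C@]1(C)C[C@H](O[Si](CC)(CC)CC)[C@H]2C(CN(C)C)C(=O)O[C@@H]2[C@H]1C(=C)CO[Si](c1ccccc1)(c1ccccc1)C(C)(C)C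
F8 | step 5 | (2E)-3-(tributylstannyl)but-2-en-1-ol | OC/C=C(\C)[Sn](CCCC)(CCCC)CCCC
F9 | step 5 | (2E,4Z)-6-(tert-butyldiphenylsilyloxy)-3,5-dimethylhexa-2,4-dien-1-ol | OC/C=C(\C)/C=C(/C)CO[Si](c1ccccc1)(c1ccccc1)C(C)(C)C
F10 | step 5 | tert-butyl{[(2Z,4E)-6-(ethenyloxy)-2,4-dimethylhexa-2,4-dien-1-yl]oxy}diphenylsilane | C=COC/C=C(\C)/C=C(/C)CO[Si](c1ccccc1)(c1ccccc1)C(C)(C)C
F11 | step 5 | racemic (4Z)-6-(tert-butyldiphenylsilyloxy)-3-ethenyl-3,5-dimethylhex-4-enal | C=CC(C)(CC=O)/C=C(/C)CO[Si](c1ccccc1)(c1ccccc1)C(C)(C)C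
F12 | step 5 | C10 epimer of 19 (2R,3S,5R,6Z) | C=C[C@@](C)(C[C@H](O)[C@@H](C(=C)C(=O)OC)C(=O)N1C(=S)SC[C@H]1Cc1ccccc1)/C=C(/C)CO[Si](c1ccccc1)(c1ccccc1)C(C)(C)C
F0 | step 19 | none | none
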